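The slowness of the pairing of E with Z was my way in: its constant is far smaller than that of the first step, so I asked how long E and Z stand together.

all flasks: time 1.0 min
- summer: X 20 mM; Q 20.0 mM; everything together at the start
- noon: X 20 mM (in portions, 3, over 50 s); Q 20.0 mM; first portion at the start, last at 50 s
- midnight: X 20 mM; Q 20.0 mM (fed, over 50 s); all else is in the flask from the start; the feed brings no volume worth counting
- spring: X 20 mM (fed, over 50 s); Q 20.0 mM; all else is in the flask from the start; the feed brings no volume worth counting

    X + Q → E + Z (k1 = 170 /M/s)
    E + Z → E.Z (k2 = 0.520 /M/s)
    Q ⇌ D (K3 = 0.273, k3 = 0.0116 /s)

- which flask leads in share of E in E plus E.Z ("all alike" within 1.5 percentage points) (summer / noon / midnight / spring / all alike)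
- share of E in E plus E.Z at the end, summer
- share of E in E plus E.Z at the end, noon
- share of E in E plus E.Z at the end, midnight
- share of E in E plus E.Z at the end, spring

I carried one quantity, the pairing time τ, the inverse of the pairing constant times the charge, 96.2 s; it is the second-order half-life of E when [E] and [Z] both start at the charge.

In summer, with Q as charged, X had a half-life by the first step of 0.20 s, which lay 2.68 powers of ten below τ. At the start of summer, Q went to E and Z 290 times faster than to D, counting that step's forward rate alone. So for summer I dropped D and let [E] shoot up to the charge, with its knee near that half-life. From there, in my summer curve, [E] left at a slope of 0.208 mM/s and bent along the charge times τ/(τ+t). That summer curve crossed [E.Z] at t = τ, later than the reading at 60 s, and since the pairing arrow has no return, the level it ran towards was zero.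

At noon, midnight and spring, where E arrived late, I dropped D as well, but as an untested guess, and I assumed that each bit of X or Q met its partner at once. I counted a contact time θ, the square of [E] over the charge summed along the run, and took the share as τ/(τ+θ). A steady feed gave a third of the feed time plus the time after it, and the portions at noon gave steps.

| flask | θ | share of E |
|---|---|---|
| summer | 60 s | 61.6 % |
| noon | 23.9 s | 80.1 % |
| midnight, spring | 26.7 s | 78.3 % |

So I committed to noon, whose share stood higher than the others.

The forecast also named noon, with 62.1 % for summer, 80.9 % for noon, 79.7 % for midnight and 78.8 % for spring, each a little above my figures, and called its ranking “a rough estimate”.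

The simulation put noon first: summer 62.8 %, noon 81.4 %, midnight 79.5 %, spring 79.7 %. With the loss of Q to D struck out both ways, noon read 81.6 %, so the step I dropped moved it by 0.20 percentage points. For summer at 10.0 min, τ gave 13.8 %, and the flask read 14.0 %. Summer left until 1.5 min stood just short of τ, so τ gave a share of 51.7 % with E still ahead of E.Z. The computed flask gave 52.6 %, with E at 52.4 % and E.Z at 47.1 %.

(The numbers of this flask are made up; the flask was simulated.)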